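Ring B of the target, the cyclopentenone C5–C9 (spiro locants), carries at C9 a tertiary hydroxyl and an acetyl group next to alkene carbon C8: the 4-acyl-4-hydroxycyclopentenone pattern that an acyloin ring contraction leaves behind. Everything rests on disconnecting the C8–C9 bond to a six-membered tertiary α-ketol, a 4-hydroxy-4,5,6-trimethylcyclohex-5-ene-1,3-dione whose C2 is the spiro carbon shared with the tetrahydrofuran (ring A). In one operation the α-ketol shift moves the vinylic carbon from the carbinol carbon to the adjacent ketone, closes ring B, turns the carbinol carbon into the acetyl group and relays its configuration to C9. The precursor is assembled from a phytol-derived iodide and a protected trimethylresorcinol by oxidative spiroetherification and reagent-controlled dienolate hydroxylation.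

Key step: step 12

Remark on locants: spiro-nomenclature locants are used for all spirocycles (ring A = O1, C2, C3, C4, spiro C5; ring B = the carbocycle). In the target C6 is the ring ketone, C7=C8 the alkene and C9 the carbinol carbon with the acetyl group; in the six-membered precursor C6 is the isolated ketone, C7 the hydroxylated carbon, C8=C9 the alkene and C10 the enone carbonyl.

Remark on configuration: the target as drawn is (2S,5R,9S,4′R,8′R); its ether carbon C2 (S) corresponds to the (3S) tertiary carbinol that phytol gives with the L-(+)-tartrate epoxidation catalyst.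

Assumption: the (+)-(2R,8aS) antipode of the (camphorylsulfonyl)oxaziridine is taken as the one that favours the (7S) carbinol in step 11; the sense of induction on this dienolate cannot be predicted with confidence, and the antipodal reagent would be used instead with no other change.

Step 1
Reactants: 1 (E,7R,11R)-phytol
Product: 2 [(2S,3S)-3-methyl-3-[(4R,8R)-4,8,12-trimethyltridecyl]oxiran-2-yl]methanol
Conditions: Ti(OiPr)4 (cat.), L-(+)-diethyl tartrate (cat.), tBuOOH, 4 Å molecular sieves, CH2Cl2, −20 °C
Reagents that add atoms: tert-butyl hydroperoxide, CC(C)(C)OO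
Why: Sharpless asymmetric epoxidation of an E-trisubstituted allylic alcohol, in which the titanium tartrate complex from L-(+)-diethyl tartrate delivers oxygen to the alkene face that gives the (2S,3S)-epoxide, as with geraniol; C3 is the future ether carbon C2 of the target.

Step 2
Reactants: 2 [(2S,3S)-3-methyl-3-[(4R,8R)-4,8,12-trimethyltridecyl]oxiran-2-yl]methanol
Product: 3 (3S,7R,11R)-3,7,11,15-tetramethylhexadecane-1,3-diol
Conditions: NaAlH2(OCH2CH2OMe)2, THF, 0 °C → rt
Reagents that add atoms: none
Why: Regioselective reductive opening of a 2,3-epoxy alcohol, in which the aluminium hydride bound to the C1 alkoxide delivers hydride to C2, so the C3–O bond and the (3S) configuration are kept.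

Step 3
Reactants: 3 (3S,7R,11R)-3,7,11,15-tetramethylhexadecane-1,3-diol
Product: 4 (3S,7R,11R)-1-iodo-3,7,11,15-tetramethylhexadecan-3-ol
Conditions: I2, PPh3, imidazole, CH2Cl2, 0 °C
Reagents that add atoms: iodine, II
Why: Appel-type iodination, in which only the primary hydroxyl forms an alkoxyphosphonium ion that iodide can displace by SN2, the tertiary hydroxyl being too hindered; no stereocentre is touched.

Step 4
Reactants: 4 (3S,7R,11R)-1-iodo-3,7,11,15-tetramethylhexadecan-3-ol
Product: 5 triethyl{[(3S,7R,11R)-1-iodo-3,7,11,15-tetramethylhexadecan-3-yl]oxy}silane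
Conditions: Et3SiOTf, 2,6-lutidine, CH2Cl2, −78 → 0 °C
Reagents that add atoms: triethylsilyl trifluoromethanesulfonate, CC[Si](CC)(CC)OS(=O)(=O)C(F)(F)F
Why: Silylation of a hindered tertiary alcohol with a silyl triflate and a non-nucleophilic base; the ether masks the hydroxyl against the aryllithium of step 8 and the primary iodide is inert to these conditions.

Step 5
Reactants: 6 1,2,3-trimethylbenzene
Product: 7 1,5-dibromo-2,3,4-trimethylbenzene
Conditions: Br2 (2.1 equiv), I2 (cat.), CH2Cl2, 0 °C → rt, dark
Reagents that add atoms: bromine, BrBr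
Why: Electrophilic aromatic bromination, in which the two ring positions that are each ortho and para to two methyl groups are far more activated than the third; working cold in the dark spares the benzylic positions.

Step 6
Reactants: 7 1,5-dibromo-2,3,4-trimethylbenzene
Product: 8 4,5,6-trimethylbenzene-1,3-diol
Conditions: Pd2(dba)3 (cat.), tBuXPhos (cat.), KOH, 1,4-dioxane/H2O, 100 °C, argon; then aq. HCl
Reagents that add atoms: potassium hydroxide, [K+].[OH-]
Why: Palladium-catalysed C–O cross-coupling of aryl bromides with hydroxide, for which the bulky biaryl phosphine allows reductive elimination next to an ortho methyl group; the dipotassium resorcinolate is protonated in the work-up.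

Step 7
Reactants: 8 4,5,6-trimethylbenzene-1,3-diol
Product: 9 1,5-bis(methoxymethoxy)-2,3,4-trimethylbenzene
Conditions: MeOCH2Cl, iPr2NEt, CH2Cl2, 0 °C → rt
Reagents that add atoms: chloromethyl methyl ether, COCCl
Why: Williamson-type O-alkylation of both phenols to methoxymethyl acetals, chosen because they direct metalation strongly and later come off under acid mild enough to spare a tertiary alcohol, which aryl methyl ethers would not allow.

Step 8
Reactants: 9 1,5-bis(methoxymethoxy)-2,3,4-trimethylbenzene, 5 triethyl{[(3S,7R,11R)-1-iodo-3,7,11,15-tetramethylhexadecan-3-yl]oxy}silane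
Product: 11 {[(3S,7R,11R)-1-[2,6-bis(methoxymethoxy)-3,4,5-trimethylphenyl]-3,7,11,15-tetramethylhexadecan-3-yl]oxy}triethylsilane, via aryllithium 10 (not isolated)
Conditions: nBuLi, TMEDA, THF, 0 °C; then 5, −78 °C → rt
Reagents that add atoms: none
Why: Directed ortho-metalation at the only ring C–H, which is flanked by both methoxymethoxy groups, followed by SN2 alkylation of the aryllithium by the primary iodide; the silyl-protected carbinol centre is not involved.

Step 9
Reactants: 11 {[(3S,7R,11R)-1-[2,6-bis(methoxymethoxy)-3,4,5-trimethylphenyl]-3,7,11,15-tetramethylhexadecan-3-yl]oxy}triethylsilane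
Product: 12 2-[(3S,7R,11R)-3-hydroxy-3,7,11,15-tetramethylhexadecyl]-4,5,6-trimethylbenzene-1,3-diol
Conditions: HCl (1 M aq., cat.), MeOH/THF, rt, argon
Reagents that add atoms: none
Why: Acid-catalysed solvolysis of the two aryl methoxymethyl acetals and of the triethylsilyl ether in one operation; at room temperature the unactivated tertiary alcohol should not ionise, so neither chroman formation nor loss of configuration is expected.

Step 10
Reactants: 12 2-[(3S,7R,11R)-3-hydroxy-3,7,11,15-tetramethylhexadecyl]-4,5,6-trimethylbenzene-1,3-diol
Product: 13 (2S)-10-hydroxy-2,7,8,9-tetramethyl-2-[(4R,8R)-4,8,12-trimethyltridecyl]-1-oxaspiro[4.5]deca-7,9-dien-6-one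
Conditions: PhI(OAc)2 (1.05 equiv), (CF3)2CHOH, 0 °C
Reagents that add atoms: none
Why: Oxidative dearomatisation of a phenol by hypervalent (trivalent) iodine, in which the tethered tertiary hydroxyl attacks the ring carbon between the two oxygens (5-exo spirocyclisation closing ring A) in a non-nucleophilic solvent; the vinylogous acid formed interconverts its two enol forms, so the spiro carbon is not yet a fixed stereocentre.

Step 11
Reactants: 13 (2S)-10-hydroxy-2,7,8,9-tetramethyl-2-[(4R,8R)-4,8,12-trimethyltridecyl]-1-oxaspiro[4.5]deca-7,9-dien-6-one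
Product: 15 (2S,5S,7S)-7-hydroxy-2,7,8,9-tetramethyl-2-[(4R,8R)-4,8,12-trimethyltridecyl]-1-oxaspiro[4.5]dec-8-ene-6,10-dione, via sodium dienolate 14 (not isolated)
Conditions: NaN(SiMe3)2, THF, −78 °C; then (+)-(2R,8aS)-(camphorylsulfonyl)oxaziridine, −78 → −20 °C; then AcOH, −40 °C
Reagents that add atoms: (+)-(2R,8aS)-(camphorylsulfonyl)oxaziridine, CC1(C)[C@@H]2CC[C@]13CS(=O)(=O)N4O[C@@]34C2
Why: Davis oxaziridine hydroxylation of an enolate, in which the symmetrical dienolate 14 is oxygenated at one of its two equivalent nucleophilic carbons, fixing C5 and creating C7; the enantiopure reagent is relied on to choose between the two mirror-related carbons that the remote C2 centre cannot tell apart, attack anti to the lone pairs of O1 is expected to place the hydroxyl trans to O1, and minor diastereomers are to be removed by chromatography.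

Step 12
Reactants: 15 (2S,5S,7S)-7-hydroxy-2,7,8,9-tetramethyl-2-[(4R,8R)-4,8,12-trimethyltridecyl]-1-oxaspiro[4.5]dec-8-ene-6,10-dione
Product: 16 alpha-tocospiro A, (2S,5R,9S)-9-acetyl-9-hydroxy-2,7,8-trimethyl-2-[(4R,8R)-4,8,12-trimethyltridecyl]-1-oxaspiro[4.4]non-7-en-6-one
Conditions: Al(OtBu)3 (1.5 equiv), PhMe, 80 °C; then H2O
Reagents that add atoms: none
Why: Exchange of one tert-butoxide gives the aluminium alkoxide of the C7 hydroxyl, which chelates the C6 carbonyl and holds O–C7–C6=O syn-periplanar, so the C7–C8 bond stands out of the carbonyl plane in line with its π* orbital and C8 shifts suprafacially from C7 to C6 while C7 becomes the acetyl carbonyl (α-ketol or acyloin rearrangement; the tert-butoxide has no hydride to transfer, so the ketones are not reduced). The closest known reactions are the contraction of hop α-acids to iso-α-acids and the aluminium-alkoxide-mediated D-homoannulation of tertiary α-ketols. Ring B is closed by the 1,2-shift itself, a six-to-five ring contraction through a three-membered bridged transition state, not by an exo or endo cyclisation. The new stereocentre C9 of 16 (C6 of 15) is controlled by the C7 configuration of 15: in the chelate the C7 methyl is axial on the O1 face, C8 adds to the opposite face of the C6 carbonyl, and the acetyl group ends syn to O1, while C5 and C2 are not touched. The step needs vinyl migration in preference to methyl migration and contraction in preference to reversal. The higher migratory aptitude of the sp2 carbon, the relief of the non-enolisable 1,3-dione and the formation of an unstrained methyl ketone should secure both.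

Locant map for step 12: C6, C7, C8, C9, C10 of 15 become C9, the acetyl carbonyl carbon, C8, C7, C6 of 16; the bond formed is C8–C9 of 16.

Compound list
1 | (E,7R,11R)-phytol, (2E,7R,11R)-3,7,11,15-tetramethylhexadec-2-en-1-ol | CC(C)CCC[C@@H](C)CCC[C@@H](C)CCC/C(C)=C/CO | starting material
2 | [(2S,3S)-3-methyl-3-[(4R,8R)-4,8,12-trimethyltridecyl]oxiran-2-yl]methanol | OC[C@@H]1O[C@@]1(C)CCC[C@H](C)CCC[C@H](C)CCCC(C)C | intermediate
3 | (3S,7R,11R)-3,7,11,15-tetramethylhexadecane-1,3-diol | OCC[C@@](C)(O)CCC[C@H](C)CCC[C@H](C)CCCC(C)C | intermediate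
4 | (3S,7R,11R)-1-iodo-3,7,11,15-tetramethylhexadecan-3-ol | ICC[C@@](C)(O)CCC[C@H](C)CCC[C@H](C)CCCC(C)C | intermediate
5 | triethyl{[(3S,7R,11R)-1-iodo-3,7,11,15-tetramethylhexadecan-3-yl]oxy}silane | ICC[C@@](C)(O[Si](CC)(CC)CC)CCC[C@H](C)CCC[C@H](C)CCCC(C)C | intermediate
6 | 1,2,3-trimethylbenzene | Cc1cccc(C)c1C | starting material
7 | 1,5-dibromo-2,3,4-trimethylbenzene | Cc1c(C)c(Br)cc(Br)c1C | intermediate
8 | 4,5,6-trimethylbenzene-1,3-diol | Cc1c(C)c(O)cc(O)c1C | intermediate
9 | 1,5-bis(methoxymethoxy)-2,3,4-trimethylbenzene | COCOc1cc(OCOC)c(C)c(C)c1C | intermediate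
10 | [2,6-bis(methoxymethoxy)-3,4,5-trimethylphenyl]lithium | [Li]c1c(OCOC)c(C)c(C)c(C)c1OCOC | intermediate
11 | {[(3S,7R,11R)-1-[2,6-bis(methoxymethoxy)-3,4,5-trimethylphenyl]-3,7,11,15-tetramethylhexadecan-3-yl]oxy}triethylsilane | COCOc1c(C)c(C)c(C)c(OCOC)c1CC[C@@](C)(O[Si](CC)(CC)CC)CCC[C@H](C)CCC[C@H](C)CCCC(C)C | intermediate
12 | 2-[(3S,7R,11R)-3-hydroxy-3,7,11,15-tetramethylhexadecyl]-4,5,6-trimethylbenzene-1,3-diol | Cc1c(C)c(O)c(CC[C@@](C)(O)CCC[C@H](C)CCC[C@H](C)CCCC(C)C)c(O)c1C | intermediate
13 | (2S)-10-hydroxy-2,7,8,9-tetramethyl-2-[(4R,8R)-4,8,12-trimethyltridecyl]-1-oxaspiro[4.5]deca-7,9-dien-6-one (spiro carbon left undefined, it is equilibrated by enol–enol proton transfer) | CC1=C(C)C(=O)C2(CC[C@](C)(CCC[C@H](C)CCC[C@H](C)CCCC(C)C)O2)C(O)=C1C | intermediate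
14 | sodium (2S)-2,7,8,9-tetramethyl-6-oxo-2-[(4R,8R)-4,8,12-trimethyltridecyl]-1-oxaspiro[4.5]deca-7,9-dien-10-olate | CC1=C(C)C(=O)C2(CC[C@](C)(CCC[C@H](C)CCC[C@H](C)CCCC(C)C)O2)C([O-])=C1C.[Na+] | intermediate
15 | (2S,5S,7S)-7-hydroxy-2,7,8,9-tetramethyl-2-[(4R,8R)-4,8,12-trimethyltridecyl]-1-oxaspiro[4.5]dec-8-ene-6,10-dione | C[C@]1(O)C(C)=C(C)C(=O)[C@@]2(CC[C@](C)(CCC[C@H](C)CCC[C@H](C)CCCC(C)C)O2)C1=O | intermediate
16 | alpha-tocospiro A, (2S,5R,9S)-9-acetyl-9-hydroxy-2,7,8-trimethyl-2-[(4R,8R)-4,8,12-trimethyltridecyl]-1-oxaspiro[4.4]non-7-en-6-one | CC(=O)[C@]1(O)C(C)=C(C)C(=O)[C@@]12CC[C@](C)(CCC[C@H](C)CCC[C@H](C)CCCC(C)C)O2 | target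

Total step count: 12. Longest linear sequence: 9 steps (steps 1–4 and 8–12, from phytol); the arene branch is steps 5–7.

Steps most likely to fail

1. Step 12, the ring contraction. In the chelate the C7–methyl bond is as well aligned with the C6 carbonyl as the C7–C8 bond, so methyl migration may compete with or overtake the vinyl shift and give a six-membered enedione isomer. The fallback sets out from 15 and comes back at 16; it carries out the contraction in two stages through that isomer. Methyl migration in the aluminium chelate of 15 puts the methyl group on C6 on the O1 face and gives (2S,5R,10R)-10-hydroxy-2,7,8,10-tetramethyl-2-[(4R,8R)-4,8,12-trimethyltridecyl]-1-oxaspiro[4.5]dec-7-ene-6,9-dione F1, which would be isolated. F1 is again a tertiary α-ketol, now with the spiro carbon C5 next to the carbinol carbon. A second treatment with Al(OtBu)3 in toluene lets C5, a quaternary oxygen-bearing carbon of high migratory aptitude, shift from C10 to the C9 carbonyl. This acyloin contraction with a different migrating group closes the same cyclopentenone and turns C10 into the acetyl group. The same chelate geometry (methyl axial on the O1 face) places the acetyl group syn to O1 with retention at C5, so 16 should result.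

2. Step 11, the dienolate hydroxylation. The oxidant may prefer the dienolate face syn to O1, which is the sterically smaller flank, or may discriminate poorly between the two nucleophilic carbons, so that the (5S,7S) isomer is formed only as a minor product. The fallback sets out from 13 and comes back at 16; it switches to the C7 epimer and to an unchelated shift. With the antipodal (−)-(2S,8aR)-(camphorylsulfonyl)oxaziridine on dienolate 14, hydroxylation from the face syn to O1 gives (2S,5S,7R)-7-hydroxy-2,7,8,9-tetramethyl-2-[(4R,8R)-4,8,12-trimethyltridecyl]-1-oxaspiro[4.5]dec-8-ene-6,10-dione F2. F2 is rearranged as its potassium alkoxide under non-chelating conditions (KN(SiMe3)2, 18-crown-6, THF, −40 → 0 °C). There the alkoxide oxygen avoids eclipsing the C6 carbonyl and sits axial, the ring takes the other half-chair, and C8 adds to the face of C6 opposite to that used in the chelate. Because C7 is inverted as well, the acetyl group again ends syn to O1 and 16 is expected. This uses the known divergence between base-mediated and Lewis-acid-mediated acyloin rearrangements to make either face of hydroxylation productive.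

3. Step 10, the oxidative spiroetherification. The cationic intermediate may be captured at a methyl-bearing ring carbon by acetate or solvent faster than at the alkyl-bearing carbon by the hindered tertiary hydroxyl, or the enol product may be oxidised a second time. The fallback sets out from 12 and comes back at 15; it reverses the order of the two C–O bond formations. 12 is oxidised with PhI(OCOCF3)2 in MeCN/H2O at 0 °C so that water is added on purpose at a methyl-bearing carbon (hydroxylative dearomatisation). This gives (6S)-3,6-dihydroxy-2-[(3S,7R,11R)-3-hydroxy-3,7,11,15-tetramethylhexadecyl]-4,5,6-trimethylcyclohexa-2,4-dien-1-one F3 together with its 6R epimer. The 2-alkyl-1,3-dione enol of F3 is then closed onto the side-chain hydroxyl with PhI(OAc)2 in CH2Cl2 (oxidative cycloetherification at the α-carbon of a 1,3-dicarbonyl compound). That gives 15 after chromatographic separation of diastereomers; steps 10 and 11 are bypassed and reagent control is given up.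

Further compounds
F1 | step 12 | (2S,5R,10R)-10-hydroxy-2,7,8,10-tetramethyl-2-[(4R,8R)-4,8,12-trimethyltridecyl]-1-oxaspiro[4.5]dec-7-ene-6,9-dione | C[C@]1(O)C(=O)C(C)=C(C)C(=O)[C@@]12CC[C@](C)(CCC[C@H](C)CCC[C@H](C)CCCC(C)C)O2
F2 | step 11 | (2S,5S,7R)-7-hydroxy-2,7,8,9-tetramethyl-2-[(4R,8R)-4,8,12-trimethyltridecyl]-1-oxaspiro[4.5]dec-8-ene-6,10-dione | C[C@@]1(O)C(C)=C(C)C(=O)[C@@]2(CC[C@](C)(CCC[C@H](C)CCC[C@H](C)CCCC(C)C)O2)C1=O
F3 | step 10 | (6S)-3,6-dihydroxy-2-[(3S,7R,11R)-3-hydroxy-3,7,11,15-tetramethylhexadecyl]-4,5,6-trimethylcyclohexa-2,4-dien-1-one | C[C@]1(O)C(C)=C(C)C(O)=C(CC[C@@](C)(O)CCC[C@H](C)CCC[C@H](C)CCCC(C)C)C1=O
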